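**Plan**

- Retrosynthesis: the pyranone is opened at O1–C2 (SN2 ring closure), then C2–C3 is cut (aldol of a propanoyl group on C4a with acetaldehyde). The C8–CH bond of the side chain (Friedel–Crafts alkylation with hex-2-enal) and the C6–prenyl bond follow, back to commercial flopropione.
- Enabling feature: O1 and the ester carbon are 1,6-related through C8a–C8–CH–CH2, so the target is a ring-opened 3,4-dihydrocoumarin. O1 is therefore carried as the ring oxygen of a temporary six-membered lactone, which sets it apart from O5 and O7 (both MOM ethers) and stores the ester.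
- Forward order: the benzene ring is bought. C6-prenylation, O7 protection, C8 alkylation with lactol then lactone formation on O1, O5 protection, syn-aldol, lactone methanolysis (frees O1–H, gives the methyl ester), closure of the pyranone as the last ring, deprotection.
- Stereochemistry: the side-chain centre comes from iminium catalysis with an (R)-diarylprolinol silyl ether. C3 and the C2 carbinol come from a reagent-controlled syn-aldol (Ipc2B enolate). C2 is inverted in the ring closure, which gives 2S,3S (trans).

Key step: step 8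

Assumption: the sense of induction of the aminocatalyst (step 3) and of the borane (step 6) is taken from the usual face-shielding and chair transition-state models; if either proves reversed on this substrate, the antipodal reagent is used and nothing else changes.

**Route**

Step 1
Reactants: 1 flopropione [1-(2,4,6-trihydroxyphenyl)propan-1-one]; 2 prenyl bromide
Product: 3 1-[2,4,6-trihydroxy-3-(3-methylbut-2-en-1-yl)phenyl]propan-1-one
Conditions: prenyl bromide (1.0 equiv), KOH (10% aq), 0 °C to rt
Reagents that add atoms: prenyl bromide, CC(C)=CCBr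
Why: C-alkylation of the acylphloroglucinol phenoxide in water (C-prenylation) should give the mono-C-prenyl ketone, since the two free ring carbons are equivalent and one equivalent of halide limits over-alkylation.

Step 2
Reactants: 3; 4 chloromethyl methyl ether (MOMCl)
Product: 5 1-[2,6-dihydroxy-4-(methoxymethoxy)-3-(3-methylbut-2-en-1-yl)phenyl]propan-1-one
Conditions: MOMCl (1.05 equiv), K2CO3, acetone, 0 °C
Reagents that add atoms: chloromethyl methyl ether, COCCl
Why: Williamson-type O-alkylation should take place at the 4-OH (the later O7), which is para to the ketone, the most acidic hydroxyl and the only one not chelated to the carbonyl.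

Step 3
Reactants: 5; 6 (E)-hex-2-enal
Product: 7 1-[(4S)-2,7-dihydroxy-5-(methoxymethoxy)-6-(3-methylbut-2-en-1-yl)-4-propyl-3,4-dihydro-2H-chromen-8-yl]propan-1-one (lactol, both C2 epimers)
Conditions: (R)-2-[diphenyl(trimethylsilyloxy)methyl]pyrrolidine (20 mol %), PhCO2H (20 mol %), toluene, 0 °C
Reagents that add atoms: (E)-hex-2-enal, CCC/C=C/C=O
Why: Iminium-catalysed Friedel–Crafts alkylation/hemiacetalisation of an electron-rich phenol with an enal: C5 of 5 is the only unsubstituted ring carbon, the adduct is trapped as a lactol by the adjacent free OH (the future O1, the other ortho oxygen being the MOM ether), and the (R)-catalyst shields one face of the E-iminium ion so that the arene adds to the beta-carbon from the other face, which should give 4S.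

Step 4
Reactants: 7
Product: 8 (4S)-7-hydroxy-5-(methoxymethoxy)-6-(3-methylbut-2-en-1-yl)-8-propanoyl-4-propyl-3,4-dihydro-2H-chromen-2-one
Conditions: nPr4N[RuO4] (5 mol %), NMO, 4 Å molecular sieves, CH2Cl2, rt
Reagents that add atoms: none
Why: Perruthenate-catalysed oxidation of a lactol to the lactone with NMO as terminal oxidant should leave the chelated phenol, the MOM ether, the trisubstituted alkene and the C4 stereocentre untouched.

Step 5
Reactants: 8; 4 chloromethyl methyl ether
Product: 9 (4S)-5,7-bis(methoxymethoxy)-6-(3-methylbut-2-en-1-yl)-8-propanoyl-4-propyl-3,4-dihydro-2H-chromen-2-one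
Conditions: NaH (1.05 equiv), DMF, 0 °C; MOMCl
Reagents that add atoms: chloromethyl methyl ether, COCCl
Why: O-alkylation of the sodium phenoxide (Williamson-type MOM protection) can only occur at the C7 hydroxyl of 8 (the later O5), because the future O1 is held in the lactone, and one equivalent of NaH removes only the phenolic proton.

Step 6
Reactants: 9; 10 acetaldehyde
Product: 12 (4S)-8-[(2S,3R)-3-hydroxy-2-methylbutanoyl]-5,7-bis(methoxymethoxy)-6-(3-methylbut-2-en-1-yl)-4-propyl-3,4-dihydro-2H-chromen-2-one, via Z-boron enolate 11 (not isolated)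
Conditions: (−)-Ipc2BOTf [from (+)-α-pinene], iPr2NEt, CH2Cl2, −78 °C; MeCHO, −78 to −20 °C; then MeOH, pH 7 buffer, 30% H2O2, 0 °C
Reagents that add atoms: acetaldehyde, CC=O
Why: Boron-mediated aldol addition: the boron triflate and amine should enolise only the ketone (the more Lewis-basic carbonyl) to the Z-enolate 11, whose closed chair transition state gives the 2,3-syn aldol, and the isopinocampheyl ligands select the aldehyde face so that the alpha-carbon becomes S and the carbinol carbon R, independent of the remote C4 centre.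

Step 7
Reactants: 12; 13 methanol
Product: 14 methyl (3S)-3-{2-hydroxy-3-[(2S,3R)-3-hydroxy-2-methylbutanoyl]-4,6-bis(methoxymethoxy)-5-(3-methylbut-2-en-1-yl)phenyl}hexanoate
Conditions: K2CO3 (0.2 equiv), MeOH, 0 °C, short reaction time; NH4Cl (aq); used at once
Reagents that add atoms: methanol, CO
Why: Base-catalysed transesterification of the aryl lactone (acyl–oxygen cleavage, phenoxide as leaving group) should be fast at 0 °C and gives the methyl ester and the free O1–H phenol at once, the brief, cold, catalytic treatment being chosen to spare the beta-hydroxy ketone.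

Step 8
Reactants: 14
Product: 16 methyl (3S)-3-[(2S,3S)-5,7-bis(methoxymethoxy)-2,3-dimethyl-6-(3-methylbut-2-en-1-yl)-4-oxo-3,4-dihydro-2H-chromen-8-yl]hexanoate, via alkoxyphosphonium phenoxide 15 (not isolated)
Conditions: PPh3 (1.5 equiv), DIAD (1.5 equiv), THF, 0 °C to rt
Reagents that add atoms: none
Why: Mitsunobu cyclodehydration: PPh3/DIAD convert the side-chain carbinol of 14 into the alkoxyphosphonium ion 15 while the betaine deprotonates the only free phenol (O1–H, acidified by the ortho ketone), and the phenoxide displaces Ph3P=O intramolecularly. The closest known reaction type is the Mitsunobu closure of ortho-hydroxyaryl beta-hydroxyalkyl ketones to 2,3-dialkylchroman-4-ones. The pyranone ring closes in the 6-exo-tet mode by forming O1–C2. C2 is the only stereocentre changed: SN2 inversion turns the R carbinol into 2S, while C3 (S, from step 6) is not touched, so the syn aldol gives the 2,3-trans ring. The step needs O1 to react rather than O5 or O7, and substitution to outrun E1cB loss of the activated oxygen; the first is secured because O1 was masked as the lactone oxygen until step 7 while O5 and O7 carry MOM groups, the second by the neutral, cold conditions and the high effective molarity of the chelated phenoxide.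

Step 9
Reactants: 16
Product: 17 methyl (3S)-3-[(2S,3S)-5,7-dihydroxy-2,3-dimethyl-6-(3-methylbut-2-en-1-yl)-4-oxo-3,4-dihydro-2H-chromen-8-yl]hexanoate (target)
Conditions: HCl (3 M aq), MeOH, 40 °C
Reagents that add atoms: none
Why: Acid-catalysed acetal exchange should remove both MOM groups as dimethoxymethane; methanol as solvent keeps the side chain as the methyl ester, the mild acid should neither cyclise the prenyl group onto O5 or O7 nor open the pyranone, and C3 stays in its more stable trans arrangement.

**Compound list**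

1 | flopropione, 1-(2,4,6-trihydroxyphenyl)propan-1-one | CCC(=O)c1c(O)cc(O)cc1O | starting material
2 | prenyl bromide, 1-bromo-3-methylbut-2-ene | CC(C)=CCBr | starting material
3 | 1-[2,4,6-trihydroxy-3-(3-methylbut-2-en-1-yl)phenyl]propan-1-one | CCC(=O)c1c(O)cc(O)c(CC=C(C)C)c1O | intermediate
4 | chloromethyl methyl ether | COCCl | starting material
5 | 1-[2,6-dihydroxy-4-(methoxymethoxy)-3-(3-methylbut-2-en-1-yl)phenyl]propan-1-one | CCC(=O)c1c(O)cc(OCOC)c(CC=C(C)C)c1O | intermediate
6 | (E)-hex-2-enal | CCC/C=C/C=O | starting material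
7 | 1-[(4S)-2,7-dihydroxy-5-(methoxymethoxy)-6-(3-methylbut-2-en-1-yl)-4-propyl-3,4-dihydro-2H-chromen-8-yl]propan-1-one (lactol, C2 epimers) | CCC[C@H]1CC(O)Oc2c(C(=O)CC)c(O)c(CC=C(C)C)c(OCOC)c12 | intermediate
8 | (4S)-7-hydroxy-5-(methoxymethoxy)-6-(3-methylbut-2-en-1-yl)-8-propanoyl-4-propyl-3,4-dihydro-2H-chromen-2-one | CCC[C@H]1CC(=O)Oc2c(C(=O)CC)c(O)c(CC=C(C)C)c(OCOC)c12 | intermediate
9 | (4S)-5,7-bis(methoxymethoxy)-6-(3-methylbut-2-en-1-yl)-8-propanoyl-4-propyl-3,4-dihydro-2H-chromen-2-one | CCC[C@H]1CC(=O)Oc2c(C(=O)CC)c(OCOC)c(CC=C(C)C)c(OCOC)c12 | intermediate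
10 | acetaldehyde | CC=O | starting material
11 | (Z)-diisopinocampheylboron enolate of 9 (boron on the ketone oxygen, methyl cis to oxygen) | CCC[C@H]1CC(=O)Oc2c(C(\OB([C@@H]3C[C@@H]4C[C@H]([C@H]3C)C4(C)C)[C@@H]3C[C@@H]4C[C@H]([C@H]3C)C4(C)C)=C\C)c(OCOC)c(CC=C(C)C)c(OCOC)c12 | intermediate
12 | (4S)-8-[(2S,3R)-3-hydroxy-2-methylbutanoyl]-5,7-bis(methoxymethoxy)-6-(3-methylbut-2-en-1-yl)-4-propyl-3,4-dihydro-2H-chromen-2-one | CCC[C@H]1CC(=O)Oc2c(C(=O)[C@@H](C)[C@@H](C)O)c(OCOC)c(CC=C(C)C)c(OCOC)c12 | intermediate
13 | methanol | CO | starting material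
14 | methyl (3S)-3-{2-hydroxy-3-[(2S,3R)-3-hydroxy-2-methylbutanoyl]-4,6-bis(methoxymethoxy)-5-(3-methylbut-2-en-1-yl)phenyl}hexanoate | CCC[C@@H](CC(=O)OC)c1c(O)c(C(=O)[C@@H](C)[C@@H](C)O)c(OCOC)c(CC=C(C)C)c1OCOC | intermediate
15 | alkoxytriphenylphosphonium phenoxide zwitterion of 14 (phosphorus on the carbinol oxygen, O1 as phenoxide) | CCC[C@@H](CC(=O)OC)c1c([O-])c(C(=O)[C@@H](C)[C@@H](C)O[P+](c2ccccc2)(c2ccccc2)c2ccccc2)c(OCOC)c(CC=C(C)C)c1OCOC | intermediate
16 | methyl (3S)-3-[(2S,3S)-5,7-bis(methoxymethoxy)-2,3-dimethyl-6-(3-methylbut-2-en-1-yl)-4-oxo-3,4-dihydro-2H-chromen-8-yl]hexanoate | CCC[C@@H](CC(=O)OC)c1c(OCOC)c(CC=C(C)C)c(OCOC)c2c1O[C@@H](C)[C@H](C)C2=O | intermediate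
17 | methyl (3S)-3-[(2S,3S)-5,7-dihydroxy-2,3-dimethyl-6-(3-methylbut-2-en-1-yl)-4-oxo-3,4-dihydro-2H-chromen-8-yl]hexanoate | CCC[C@@H](CC(=O)OC)c1c(O)c(CC=C(C)C)c(O)c2c1O[C@@H](C)[C@H](C)C2=O | target

**Step count and risks**

Total step count: 9. Longest linear sequence: 9 (the route is linear from flopropione).

Steps most likely to fail:

1. Step 3. The ketone-deactivated, pentasubstituted arene may add too slowly to the iminium ion, and an uncatalysed background addition may erode the enantioselectivity. Fallback: setting out from 5, a three-component Knoevenagel/Michael/lactonisation with butanal and Meldrum's acid (pyridine, 80 °C) should proceed through 5-butylidene-2,2-dimethyl-1,3-dioxane-4,6-dione F1. With loss of acetone and carbon dioxide this gives the racemic lactone F2, again closed on the only free ortho hydroxyl. F2 is resolved by preparative chromatography on a chiral stationary phase, and the 4S enantiomer re-enters the route as 8.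

2. Step 6. Facial selection by the chiral borane may be incomplete, and some enolisation of the aryl lactone may compete. Fallback: setting out from 9, an aldol addition with the achiral reagent nBu2BOTf/iPr2NEt and acetaldehyde should give the syn aldol as a mixture of 12 and its (2R,3S) side-chain diastereomer F3. Lipase-catalysed acylation (Burkholderia cepacia lipase, vinyl acetate) is expected, by the usual empirical rule for secondary carbinols, to acetylate the R carbinol of 12 to the acetate F4, which is separated from unchanged F3. K2CO3 in MeOH then cleaves the acetate and the lactone together and comes back to the route at 14.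

3. Step 8. E1cB loss of the activated oxygen may precede substitution, and re-addition of the phenol to the resulting enone would scramble C2. Fallback: setting out from 12, the elimination is made deliberate. MsCl/Et3N gives the mesylate F5 and DBU the (E)-2-methylbut-2-enoyl lactone F6. K2CO3 in MeOH then opens the lactone, the freed O1 phenoxide adds to the enone (6-endo-trig oxa-Michael) and C3 equilibrates to trans. This should give 16 together with its (2R,3R) ring diastereomer F7; 16 is separated by chromatography and rejoins the route, while F7 is re-equilibrated under the same basic conditions.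

**Further compounds**

F1 | step 3 | 5-butylidene-2,2-dimethyl-1,3-dioxane-4,6-dione | CCCC=C1C(=O)OC(C)(C)OC1=O
F2 | step 3 | racemic 7-hydroxy-5-(methoxymethoxy)-6-(3-methylbut-2-en-1-yl)-8-propanoyl-4-propyl-3,4-dihydro-2H-chromen-2-one | CCCC1CC(=O)Oc2c(C(=O)CC)c(O)c(CC=C(C)C)c(OCOC)c12
F3 | step 6 | (4S)-8-[(2R,3S)-3-hydroxy-2-methylbutanoyl]-5,7-bis(methoxymethoxy)-6-(3-methylbut-2-en-1-yl)-4-propyl-3,4-dihydro-2H-chromen-2-one | CCC[C@H]1CC(=O)Oc2c(C(=O)[C@H](C)[C@H](C)O)c(OCOC)c(CC=C(C)C)c(OCOC)c12
F4 | step 6 | (4S)-8-[(2S,3R)-3-acetoxy-2-methylbutanoyl]-5,7-bis(methoxymethoxy)-6-(3-methylbut-2-en-1-yl)-4-propyl-3,4-dihydro-2H-chromen-2-one | CCC[C@H]1CC(=O)Oc2c(C(=O)[C@@H](C)[C@@H](C)OC(C)=O)c(OCOC)c(CC=C(C)C)c(OCOC)c12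
F5 | step 8 | (4S)-8-[(2S,3R)-3-(methanesulfonyloxy)-2-methylbutanoyl]-5,7-bis(methoxymethoxy)-6-(3-methylbut-2-en-1-yl)-4-propyl-3,4-dihydro-2H-chromen-2-one | CCC[C@H]1CC(=O)Oc2c(C(=O)[C@@H](C)[C@@H](C)OS(C)(=O)=O)c(OCOC)c(CC=C(C)C)c(OCOC)c12
F6 | step 8 | (4S)-5,7-bis(methoxymethoxy)-8-[(E)-2-methylbut-2-enoyl]-6-(3-methylbut-2-en-1-yl)-4-propyl-3,4-dihydro-2H-chromen-2-one | CCC[C@H]1CC(=O)Oc2c(C(=O)/C(C)=C/C)c(OCOC)c(CC=C(C)C)c(OCOC)c12
F7 | step 8 | methyl (3S)-3-[(2R,3R)-5,7-bis(methoxymethoxy)-2,3-dimethyl-6-(3-methylbut-2-en-1-yl)-4-oxo-3,4-dihydro-2H-chromen-8-yl]hexanoate | CCC[C@@H](CC(=O)OC)c1c(OCOC)c(CC=C(C)C)c(OCOC)c2c1O[C@H](C)[C@@H](C)C2=O
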